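## Retrosynthetic overview

1. Numbering: C1 quaternary carbinol, C2 (OAc), C3 (OBz), C4=C5, C6 (CHOH), C7 (CH2OBz). The strategy rests on C1, which carries an oxygen and C7, being bonded to the allylic carbinol C6 beside C4=C5. The array C7(=O)–C1(O)–C6–C5=C4 is a γ,δ-unsaturated α-alkoxy acid, the retron of a glycolate Ireland–Claisen rearrangement with C7 as the carboxyl carbon.
2. Target ⇐ cyclohexene acid 14 (C1/C2 OMOM, C3 OPMB, C6 Bpin) by C–B oxidation, reduction of C7, benzoylation of O7, exchange of PMB for benzoate at O3, and MOM → Ac/OH at O2/O1.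
3. Key disconnection C1–C6: 14 ⇐ silyl ketene acetal of δ-lactone 11, which carries an (E)-vinylboronate on C4. The carbocycle closes by [3,3] ring contraction as the lactone C4–O bond breaks.
4. 11 ⇐ L-gulono-1,4-lactone: mask the terminal diol, put MOM on the two lactone hydroxyls, open with morpholine so the former ring oxygen can take PMB, translactonise to the six-membered lactone, oxidise C5 to the aldehyde, then chromium boryl olefination with Cl2CHBpin.
5. Ring order: γ-lactone (chiral pool) → δ-lactone (step 5) → cyclohexene, the only carbocycle (step 8).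

Key step: step 8

Remark: every atom keeps the number of the target atom it becomes (C7 = lactone carbonyl = sugar C1; C1–C5 = sugar C2–C6; C6 = the carbon brought in with boron; each oxygen takes the number of its carbon). Sugar locants appear only inside carbohydrate names. β is the ring face that carries C2–O, C6–O and C7 in the target; α is the face of C1–O and C3–O.

## Route

Step 1
Reactants: 1 L-gulono-1,4-lactone
Product: 2 5,6-O-isopropylidene-L-gulono-1,4-lactone
Conditions: 2-methoxypropene, TsOH·H2O (cat.), DMF, 0 °C to rt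
Reagents that add atoms: 2-methoxypropene (COC(C)=C)
Why: Kinetic acid-catalysed acetalisation with the enol ether takes the primary hydroxyl and its neighbour (O5, O4) into a terminal dioxolane and leaves the cis-diol on the lactone ring free; no stereocentre is touched.

Step 2
Reactants: 2 5,6-O-isopropylidene-L-gulono-1,4-lactone
Product: 3 5,6-O-isopropylidene-2,3-di-O-(methoxymethyl)-L-gulono-1,4-lactone
Conditions: MeOCH2Cl (excess), i-Pr2NEt, Bu4NI (cat.), CH2Cl2, 0 to 40 °C
Reagents that add atoms: chloromethyl methyl ether (COCCl)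
Why: O-alkylation of both ring hydroxyls (O1, O2) as MOM ethers under a hindered amine base that should not enolise the lactone; two identical acyclic ethers suffice because these oxygens are told apart at the end as tertiary and secondary alcohols.

Step 3
Reactants: 3 5,6-O-isopropylidene-2,3-di-O-(methoxymethyl)-L-gulono-1,4-lactone
Product: 4 4-[5,6-O-isopropylidene-2,3-di-O-(methoxymethyl)-L-gulonoyl]morpholine
Conditions: morpholine, 2-hydroxypyridine (cat.), THF, 50 °C
Reagents that add atoms: morpholine (C1COCCN1)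
Why: Aminolysis of the γ-lactone (bifunctional catalysis by 2-hydroxypyridine) gives the open-chain tertiary amide in which the former ring oxygen O3 is the only free hydroxyl, and the amide should not re-close under the basic conditions of the next step.

Step 4
Reactants: 4 4-[5,6-O-isopropylidene-2,3-di-O-(methoxymethyl)-L-gulonoyl]morpholine; 5 4-methoxybenzyl chloride
Product: 6 4-[5,6-O-isopropylidene-4-O-(4-methoxybenzyl)-2,3-di-O-(methoxymethyl)-L-gulonoyl]morpholine
Conditions: NaH, Bu4NI (cat.), DMF, 0 °C to rt
Reagents that add atoms: none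
Why: Williamson etherification of the single free hydroxyl (O3) blocks any return to the five-membered lactone; a tertiary amide is not enolised by NaH, so the MOM ether on C2 is not at risk of elimination.

Step 5
Reactants: 6 4-[5,6-O-isopropylidene-4-O-(4-methoxybenzyl)-2,3-di-O-(methoxymethyl)-L-gulonoyl]morpholine
Product: 8 4-O-(4-methoxybenzyl)-2,3-di-O-(methoxymethyl)-L-gulono-1,5-lactone, via diol amide 7 (not isolated)
Conditions: AcOH/H2O (4:1), 40 °C; then CSA (1.1 equiv), PhMe, 60 °C
Reagents that add atoms: none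
Why: Selective hydrolysis of the terminal isopropylidene acetal, then acid-promoted N-to-O acyl transfer (lactonisation of a δ-hydroxy amide, driven by protonation of the released morpholine), should close the six-membered lactone on O4, since O3 is blocked and the seven-membered alternative on O5 is disfavoured; no stereocentre is touched.

Step 6
Reactants: 8 4-O-(4-methoxybenzyl)-2,3-di-O-(methoxymethyl)-L-gulono-1,5-lactone
Product: 9 6-aldehydo-4-O-(4-methoxybenzyl)-2,3-di-O-(methoxymethyl)-L-gulono-1,5-lactone (C5 oxidised to CHO)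
Conditions: Dess–Martin periodinane, NaHCO3, CH2Cl2, 0 °C to rt
Reagents that add atoms: none
Why: Dess–Martin oxidation of the primary alcohol under buffered, non-basic conditions should give the α-acyloxy aldehyde without epimerisation at C4; the aldehyde is used crude.

Step 7
Reactants: 9 6-aldehydo-4-O-(4-methoxybenzyl)-2,3-di-O-(methoxymethyl)-L-gulono-1,5-lactone; 10 pinacol (dichloromethyl)boronate
Product: 11 (E)-6,7-dideoxy-4-O-(4-methoxybenzyl)-2,3-di-O-(methoxymethyl)-7-(4,4,5,5-tetramethyl-1,3,2-dioxaborolan-2-yl)-L-gulo-hept-6-enono-1,5-lactone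
Conditions: CrCl2, LiI, THF, rt
Reagents that add atoms: none
Why: Takai–Utimoto boryl olefination: the geminal dichromium reagent generated by divalent chromium from the dihalomethylboronate (LiI exchanges chloride for iodide) adds to the aldehyde and eliminates to the E-alkenylboronate under neutral conditions that leave C4 and the lactone intact.

Step 8
Reactants: 11 (E)-6,7-dideoxy-4-O-(4-methoxybenzyl)-2,3-di-O-(methoxymethyl)-7-(4,4,5,5-tetramethyl-1,3,2-dioxaborolan-2-yl)-L-gulo-hept-6-enono-1,5-lactone
Product: 14 1,2-bis(methoxymethoxy)-3-(4-methoxybenzyloxy)-6-(pinacolboryl)cyclohex-4-ene-1-carboxylic acid (C1–O/C3–O α; C2–O/C6–B/CO2H β), via silyl ketene acetal 12 (not isolated), via trimethylsilyl ester 13 (not isolated)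
Conditions: Me3SiCl/Et3N (premixed), KN(SiMe3)2 added slowly, THF/PhMe, −78 °C; then PhMe, 100 °C; pH 5 aqueous work-up
Reagents that add atoms: none
Why: KN(SiMe3)2 removes the C1 proton in the presence of Me3SiCl so that the lactone enolate is captured at once as the cyclic O-silyl ketene acetal 12, which on heating undergoes a concerted [3,3]-sigmatropic (Ireland–Claisen) shift in which C1–C6 forms while the lactone C4–O bond breaks, giving silyl ester 13 and, after mild aqueous work-up, acid 14. The closest known reactions are the Ireland–Claisen ring contraction of ω-alkenyl lactone silyl ketene acetals to cycloalkene carboxylic acids and the Claisen rearrangements of 3-borylallyl esters that deliver allylboronates. The cyclohexene ring (C1–C6) is closed not by a Baldwin-type attack but as a sigmatropic ring contraction through a bicyclo[2.2.2]octane-like array, in which the C2–C3 bridge between the two termini enforces a boat pericyclic transition state. C1 is set by the lactone carbinol centre C4 (destroyed as it becomes sp2), because the alkenyl arm can reach only the ketene acetal face on which it is held, and C6 is set by the E geometry of the vinylboronate, which in the enforced boat places boron outward and on the same ring face as the new carboxyl group. The step needs O-silylation to outrun β-elimination of the C2 methoxymethoxy group, which the internal quench at −78 °C should secure, and it needs the C2–O bond free to stand axial and anti to the forming bond, which is why O1 and O2 carry separate acyclic ethers and not a dioxolane.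

Step 9
Reactants: 14 1,2-bis(methoxymethoxy)-3-(4-methoxybenzyloxy)-6-(pinacolboryl)cyclohex-4-ene-1-carboxylic acid
Product: 15 6-hydroxy-1,2-bis(methoxymethoxy)-3-(4-methoxybenzyloxy)cyclohex-4-ene-1-carboxylic acid (6-OH β)
Conditions: 30% H2O2, aq. NaOH, THF, 0 °C (crude 14 used directly)
Reagents that add atoms: hydrogen peroxide (OO)
Why: Oxidation of the secondary allylic boronate by 1,2-migration of carbon from boron to oxygen in the hydroperoxide ate complex proceeds with retention, so the C6 hydroxyl should appear on the β face, trans to the C1 oxygen.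

Step 10
Reactants: 15 6-hydroxy-1,2-bis(methoxymethoxy)-3-(4-methoxybenzyloxy)cyclohex-4-ene-1-carboxylic acid
Product: 16 tert-butyldimethylsilyl 6-(tert-butyldimethylsilyloxy)-1,2-bis(methoxymethoxy)-3-(4-methoxybenzyloxy)cyclohex-4-ene-1-carboxylate
Conditions: TBSOTf (excess), 2,6-lutidine, CH2Cl2, −78 to −20 °C
Reagents that add atoms: tert-butyldimethylsilyl trifluoromethanesulfonate (CC(C)(C)[Si](C)(C)OS(=O)(=O)C(F)(F)F)
Why: Silylation of the hindered C6 hydroxyl and of the carboxylic acid by the silyl triflate; the silyl ether is the group that later keeps C6–OH out of every acylation.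

Step 11
Reactants: 16 tert-butyldimethylsilyl 6-(tert-butyldimethylsilyloxy)-1,2-bis(methoxymethoxy)-3-(4-methoxybenzyloxy)cyclohex-4-ene-1-carboxylate
Product: 17 [6-(tert-butyldimethylsilyloxy)-1,2-bis(methoxymethoxy)-3-(4-methoxybenzyloxy)cyclohex-4-en-1-yl]methanol
Conditions: LiAlH4, Et2O, 0 °C
Reagents that add atoms: none
Why: Hydride reduction of the silyl ester gives the primary alcohol C7–OH; ethers, acetals and the ring alkene are inert to LiAlH4.

Step 12
Reactants: 17 [6-(tert-butyldimethylsilyloxy)-1,2-bis(methoxymethoxy)-3-(4-methoxybenzyloxy)cyclohex-4-en-1-yl]methanol; 18 benzoyl chloride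
Product: 19 [6-(tert-butyldimethylsilyloxy)-1,2-bis(methoxymethoxy)-3-(4-methoxybenzyloxy)cyclohex-4-en-1-yl]methyl benzoate
Conditions: pyridine, DMAP (cat.), CH2Cl2, 0 °C to rt
Reagents that add atoms: none
Why: DMAP-catalysed acylation of the only free hydroxyl, the primary C7–OH, installs the first benzoate (one equivalent of acid chloride per hydroxyl) while every other oxygen is still masked.

Step 13
Reactants: 19 [6-(tert-butyldimethylsilyloxy)-1,2-bis(methoxymethoxy)-3-(4-methoxybenzyloxy)cyclohex-4-en-1-yl]methyl benzoate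
Product: 20 [6-(tert-butyldimethylsilyloxy)-3-hydroxy-1,2-bis(methoxymethoxy)cyclohex-4-en-1-yl]methyl benzoate
Conditions: DDQ, CH2Cl2/pH 7 buffer, 0 °C to rt
Reagents that add atoms: none
Why: Oxidative cleavage of the 4-methoxybenzyl ether through its benzylic oxocarbenium ion frees the allylic C3 hydroxyl while the benzoate, the MOM ethers and the TBS ether stay in place, and the distant C7 ester should not migrate under the neutral buffer.

Step 14
Reactants: 20 [6-(tert-butyldimethylsilyloxy)-3-hydroxy-1,2-bis(methoxymethoxy)cyclohex-4-en-1-yl]methyl benzoate; 18 benzoyl chloride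
Product: 21 [3-(benzoyloxy)-6-(tert-butyldimethylsilyloxy)-1,2-bis(methoxymethoxy)cyclohex-4-en-1-yl]methyl benzoate
Conditions: pyridine, DMAP (cat.), CH2Cl2, 0 °C to rt
Reagents that add atoms: none
Why: DMAP-catalysed acylation of the single free hydroxyl (allylic C3–OH) installs the second benzoate with retention at C3, since the C–O bond is not touched.

Step 15
Reactants: 21 [3-(benzoyloxy)-6-(tert-butyldimethylsilyloxy)-1,2-bis(methoxymethoxy)cyclohex-4-en-1-yl]methyl benzoate
Product: 22 [3-(benzoyloxy)-6-(tert-butyldimethylsilyloxy)-1,2-dihydroxycyclohex-4-en-1-yl]methyl benzoate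
Conditions: ZnBr2, n-PrSH, CH2Cl2, 0 °C
Reagents that add atoms: none
Why: Lewis acid–thiol cleavage of both MOM ethers (the methoxymethyl cation is trapped by the thiol) runs under non-basic conditions that should leave the benzoates and the TBS ether in place and not promote acyl migration.

Step 16
Reactants: 22 [3-(benzoyloxy)-6-(tert-butyldimethylsilyloxy)-1,2-dihydroxycyclohex-4-en-1-yl]methyl benzoate
Product: 23 [2-acetoxy-3-(benzoyloxy)-6-(tert-butyldimethylsilyloxy)-1-hydroxycyclohex-4-en-1-yl]methyl benzoate
Conditions: Ac2O, pyridine, DMAP (cat.), CH2Cl2, 0 °C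
Reagents that add atoms: acetic anhydride (CC(=O)OC(C)=O)
Why: Acylation of the secondary C2 hydroxyl; the tertiary C1 hydroxyl should not react under these conditions.

Step 17
Reactants: 23 [2-acetoxy-3-(benzoyloxy)-6-(tert-butyldimethylsilyloxy)-1-hydroxycyclohex-4-en-1-yl]methyl benzoate
Product: 24 [(1S,2S,3R,6R)-2-acetoxy-3-(benzoyloxy)-1,6-dihydroxycyclohex-4-en-1-yl]methyl benzoate (descriptors in the numbering used here)
Conditions: HF·pyridine, THF/pyridine, 0 °C to rt
Reagents that add atoms: none
Why: Fluoride-mediated desilylation under buffered acidic conditions should free C6–OH without ester migration or hydrolysis.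

## Compound list

1 | L-gulono-1,4-lactone | OC[C@H](O)[C@H]1OC(=O)[C@@H](O)[C@H]1O | starting material
2 | 5,6-O-isopropylidene-L-gulono-1,4-lactone | CC1(C)OC[C@H](O1)[C@H]2OC(=O)[C@@H](O)[C@H]2O | intermediate
3 | 5,6-O-isopropylidene-2,3-di-O-(methoxymethyl)-L-gulono-1,4-lactone | CC1(C)OC[C@H](O1)[C@H]2OC(=O)[C@@H](OCOC)[C@H]2OCOC | intermediate
4 | 4-[5,6-O-isopropylidene-2,3-di-O-(methoxymethyl)-L-gulonoyl]morpholine (free 4-OH) | CC1(C)OC[C@H](O1)[C@@H](O)[C@H](OCOC)[C@H](OCOC)C(=O)N1CCOCC1 | intermediate
5 | 4-methoxybenzyl chloride | COc1ccc(CCl)cc1 | starting material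
6 | 4-[5,6-O-isopropylidene-4-O-(4-methoxybenzyl)-2,3-di-O-(methoxymethyl)-L-gulonoyl]morpholine | CC1(C)OC[C@H](O1)[C@@H](OCc1ccc(OC)cc1)[C@H](OCOC)[C@H](OCOC)C(=O)N1CCOCC1 | intermediate
7 | 4-[4-O-(4-methoxybenzyl)-2,3-di-O-(methoxymethyl)-L-gulonoyl]morpholine (5,6-diol, not isolated) | OC[C@H](O)[C@@H](OCc1ccc(OC)cc1)[C@H](OCOC)[C@H](OCOC)C(=O)N1CCOCC1 | intermediate
8 | 4-O-(4-methoxybenzyl)-2,3-di-O-(methoxymethyl)-L-gulono-1,5-lactone (free 6-OH) | O=C1O[C@@H](CO)[C@@H](OCc2ccc(OC)cc2)[C@H](OCOC)[C@@H]1OCOC | intermediate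
9 | 6-aldehydo-4-O-(4-methoxybenzyl)-2,3-di-O-(methoxymethyl)-L-gulono-1,5-lactone | O=C1O[C@@H](C=O)[C@@H](OCc2ccc(OC)cc2)[C@H](OCOC)[C@@H]1OCOC | intermediate
10 | pinacol (dichloromethyl)boronate | ClC(Cl)B1OC(C)(C)C(C)(C)O1 | starting material
11 | (E)-6,7-dideoxy-4-O-(4-methoxybenzyl)-2,3-di-O-(methoxymethyl)-7-(pinacolboryl)-L-gulo-hept-6-enono-1,5-lactone | O=C1O[C@@H](/C=C/B2OC(C)(C)C(C)(C)O2)[C@@H](OCc2ccc(OC)cc2)[C@H](OCOC)[C@@H]1OCOC | intermediate
12 | trimethylsilyl ketene acetal of 11 (C7(OSiMe3)=C1, not isolated) | C[Si](C)(C)OC1=C(OCOC)[C@@H](OCOC)[C@H](OCc2ccc(OC)cc2)[C@H](/C=C/B2OC(C)(C)C(C)(C)O2)O1 | intermediate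
13 | trimethylsilyl ester of 14 (not isolated) | COCO[C@H]1[C@H](OCc2ccc(OC)cc2)C=C[C@@H](B2OC(C)(C)C(C)(C)O2)[C@@]1(OCOC)C(=O)O[Si](C)(C)C | intermediate
14 | 1,2-bis(methoxymethoxy)-3-(4-methoxybenzyloxy)-6-(pinacolboryl)cyclohex-4-ene-1-carboxylic acid (C1–O/C3–O α; C2–O/C6–B/CO2H β) | COCO[C@H]1[C@H](OCc2ccc(OC)cc2)C=C[C@@H](B2OC(C)(C)C(C)(C)O2)[C@@]1(OCOC)C(=O)O | intermediate
15 | 6-hydroxy-1,2-bis(methoxymethoxy)-3-(4-methoxybenzyloxy)cyclohex-4-ene-1-carboxylic acid (6-OH β) | COCO[C@H]1[C@H](OCc2ccc(OC)cc2)C=C[C@@H](O)[C@@]1(OCOC)C(=O)O | intermediate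
16 | tert-butyldimethylsilyl 6-(tert-butyldimethylsilyloxy)-1,2-bis(methoxymethoxy)-3-(4-methoxybenzyloxy)cyclohex-4-ene-1-carboxylate | COCO[C@H]1[C@H](OCc2ccc(OC)cc2)C=C[C@@H](O[Si](C)(C)C(C)(C)C)[C@@]1(OCOC)C(=O)O[Si](C)(C)C(C)(C)C | intermediate
17 | [6-(tert-butyldimethylsilyloxy)-1,2-bis(methoxymethoxy)-3-(4-methoxybenzyloxy)cyclohex-4-en-1-yl]methanol | COCO[C@H]1[C@H](OCc2ccc(OC)cc2)C=C[C@@H](O[Si](C)(C)C(C)(C)C)[C@@]1(OCOC)CO | intermediate
18 | benzoyl chloride | O=C(Cl)c1ccccc1 | starting material
19 | [6-(tert-butyldimethylsilyloxy)-1,2-bis(methoxymethoxy)-3-(4-methoxybenzyloxy)cyclohex-4-en-1-yl]methyl benzoate | COCO[C@H]1[C@H](OCc2ccc(OC)cc2)C=C[C@@H](O[Si](C)(C)C(C)(C)C)[C@@]1(OCOC)COC(=O)c1ccccc1 | intermediate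
20 | [6-(tert-butyldimethylsilyloxy)-3-hydroxy-1,2-bis(methoxymethoxy)cyclohex-4-en-1-yl]methyl benzoate | COCO[C@H]1[C@H](O)C=C[C@@H](O[Si](C)(C)C(C)(C)C)[C@@]1(OCOC)COC(=O)c1ccccc1 | intermediate
21 | [3-(benzoyloxy)-6-(tert-butyldimethylsilyloxy)-1,2-bis(methoxymethoxy)cyclohex-4-en-1-yl]methyl benzoate | COCO[C@H]1[C@H](OC(=O)c2ccccc2)C=C[C@@H](O[Si](C)(C)C(C)(C)C)[C@@]1(OCOC)COC(=O)c1ccccc1 | intermediate
22 | [3-(benzoyloxy)-6-(tert-butyldimethylsilyloxy)-1,2-dihydroxycyclohex-4-en-1-yl]methyl benzoate | O[C@H]1[C@H](OC(=O)c2ccccc2)C=C[C@@H](O[Si](C)(C)C(C)(C)C)[C@@]1(O)COC(=O)c1ccccc1 | intermediate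
23 | [2-acetoxy-3-(benzoyloxy)-6-(tert-butyldimethylsilyloxy)-1-hydroxycyclohex-4-en-1-yl]methyl benzoate | CC(=O)O[C@H]1[C@H](OC(=O)c2ccccc2)C=C[C@@H](O[Si](C)(C)C(C)(C)C)[C@@]1(O)COC(=O)c1ccccc1 | intermediate
24 | [(1S,2S,3R,6R)-2-acetoxy-3-(benzoyloxy)-1,6-dihydroxycyclohex-4-en-1-yl]methyl benzoate (CNP0160999.2) | CC(=O)O[C@H]1[C@H](OC(=O)c2ccccc2)C=C[C@@H](O)[C@@]1(O)COC(=O)c1ccccc1 | target

## Step count and risks

Total step count: 17. Longest linear sequence: 17 steps, from L-gulono-1,4-lactone.

Steps most likely to fail: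

1. Step 8 (ring contraction). β-Elimination of the C2 methoxymethoxy group from the lactone enolate may outrun silylation, the amide base may be tied up as a borate at the vinylboronate, or the enforced boat may lie too high for the silyl ketene acetal to survive heating. Fallback (open-chain glycolate Claisen rearrangement, then ring-closing metathesis), setting out from lactone alcohol 8 and returning at acid 14: I2, PPh3 and imidazole should convert 8 into the 6-deoxy-6-iodo lactone F1. Zinc dust in AcOH/THF should then expel the carboxylate by reductive β-elimination to give the open-chain hex-5-enoic acid F2, which carries the C4 terminal alkene. Esterification (EDC, DMAP) with (Z)-3-(pinacolboryl)prop-2-en-1-ol, a known reagent, gives the allyl ester F3. Its chelated potassium enolate, silylated with Me3SiCl and warmed from −78 °C to rt, should rearrange through a chair, which with the Z-alkenylboronate gives the same C1/C6 relative configuration as the boat does with the E isomer, to the diene acid F4. Ring-closing metathesis with the second-generation Grubbs catalyst (CH2Cl2, 40 °C) closes C4=C5 and gives 14. In this variant the face of attack at C1 is governed only by the neighbouring C2 centre, so diastereomers may have to be separated.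

2. Step 5 (translactonisation). The N-to-O acyl transfer may stall at diol amide 7, or the stoichiometric acid may begin to cleave the MOM and PMB ethers or move a methoxymethyl group onto the free diol before the lactone has closed. Fallback (lactol formation and oxidation in place of acyl transfer), setting out from amide 6 and returning at aldehyde 9: i-Bu2AlH in THF at −78 °C should stop at the aldehyde stage, as morpholine amides do, to give the open-chain aldehyde F5. AcOH/H2O then removes the terminal acetal and the freed O4 hydroxyl closes on the aldehyde to the pyranose hemiacetal F6. TEMPO (cat.) with PhI(OAc)2 in CH2Cl2 should oxidise the lactol to the lactone and the primary alcohol to the aldehyde in the same operation, giving 9 and making step 6 unnecessary.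

3. Step 7 (boryl olefination). The α-acyloxy aldehyde may epimerise at C4 or lose the C3 ether by β-elimination under the Lewis-acidic chromium conditions, or halide exchange at the boronate may be incomplete and conversion low. Fallback (methylenation, then cross-metathesis), setting out from aldehyde 9 and returning at vinylboronate 11: Takai–Lombardo methylenation (Zn, CH2Br2, TiCl4, THF/CH2Cl2), which is non-basic and spares the lactone, should give the vinyl lactone F7. Cross-metathesis with pinacol vinylboronate and the second-generation Grubbs catalyst (CH2Cl2, 40 °C) should then deliver the E-alkenylboronate 11 under thermodynamic control.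

## Further compounds

F1 | step 8 | 6-deoxy-6-iodo-4-O-(4-methoxybenzyl)-2,3-di-O-(methoxymethyl)-L-gulono-1,5-lactone | O=C1O[C@@H](CI)[C@@H](OCc2ccc(OC)cc2)[C@H](OCOC)[C@@H]1OCOC
F2 | step 8 | 5,6-dideoxy-4-O-(4-methoxybenzyl)-2,3-di-O-(methoxymethyl)-D-lyxo-hex-5-enonic acid | C=C[C@@H](OCc1ccc(OC)cc1)[C@H](OCOC)[C@H](OCOC)C(=O)O
F3 | step 8 | (Z)-3-(pinacolboryl)allyl ester of F2 | C=C[C@@H](OCc1ccc(OC)cc1)[C@H](OCOC)[C@H](OCOC)C(=O)OC/C=C\B1OC(C)(C)C(C)(C)O1
F4 | step 8 | open-chain diene acid (C1 quaternary with OMOM and CO2H; C6 bearing Bpin and vinyl; C3 bearing OPMB and vinyl) | C=C[C@@H](OCc1ccc(OC)cc1)[C@H](OCOC)[C@](OCOC)(C(=O)O)[C@@H](C=C)B1OC(C)(C)C(C)(C)O1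
F5 | step 5 | 5,6-O-isopropylidene-4-O-(4-methoxybenzyl)-2,3-di-O-(methoxymethyl)-aldehydo-L-gulose | CC1(C)OC[C@H](O1)[C@@H](OCc1ccc(OC)cc1)[C@H](OCOC)[C@H](OCOC)C=O
F6 | step 5 | 4-O-(4-methoxybenzyl)-2,3-di-O-(methoxymethyl)-L-gulopyranose (anomeric mixture) | OC1O[C@@H](CO)[C@@H](OCc2ccc(OC)cc2)[C@H](OCOC)[C@@H]1OCOC
F7 | step 7 | 6,7-dideoxy-4-O-(4-methoxybenzyl)-2,3-di-O-(methoxymethyl)-L-gulo-hept-6-enono-1,5-lactone | O=C1O[C@@H](C=C)[C@@H](OCc2ccc(OC)cc2)[C@H](OCOC)[C@@H]1OCOC
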